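Look first at where the west run levels off, because that plateau holds the number you need.

| flask | J | X | L | G | time |
|---|---|---|---|---|---|
| east | 0.250 M | 0.300 M | 0.0250 M |  |  |
| west | 0.250 M | 0.300 M | 0.0500 M |  |  |
| north | 0.250 M | 0.300 M | 0.0250 M | 0.0750 M | 6.0 h |

| run | time / h | [G] / M |
|---|---|---|
| east run | 0.24 | 0.0266 |
| east run | 0.38 | 0.0345 |
| east run | 0.60 | 0.0492 |
| east run | 0.95 | 0.0631 |
| east run | 1.5 | 0.0737 |
| east run | 2.4 | 0.0822 |
| east run | 3.8 | 0.0911 |
| east run | 6.0 | 0.1015 |
| west run | 0.24 | 0.0439 |
| west run | 0.38 | 0.0619 |
| west run | 0.60 | 0.0839 |
| west run | 0.95 | 0.1012 |
| west run | 1.5 | 0.1159 |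
| west run | 2.4 | 0.1221 |
| west run | 3.8 | 0.1323 |
| west run | 6.0 | 0.1326 |

(each reading ± 0.002 M)

- Overall: J + X -> G, with L as catalyst.
- Constant volume, constant temperature.
- Bound and free are read together.
- "The second partner" is X.
- An order is taken over about fifteen percent of the charge, up and down.
- A share of G counts the G that was charged too.

* reaction order in [L] at the outset, round the charge of the east run, defined at two percent of the J turned into G
* G in the north run at 6.0 h, as a share of the J charged

In the west run, G goes from 0.1323 M at 3.8 h to 0.1326 M at 6.0 h, a step inside the scatter of 0.002 M. Taking that G from the charges should leave 0.117 M of J and 0.167 M of X, yet the west readings rise no further than their scatter. My own reading is that J also leaves by a route that needs no L and speeds up with the square of [J].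

Fold this into one number, B, a selectivity factor of sorts: at the charge, the rate at which J is lost by that route over the rate at which J becomes G. With X held steady, the share of J that reaches G is ln(1+B)/B, so B of zero sends the whole charge to G and a large B sends little.

The west plateau, as read, is 53.0% of the J charged, and trying values until the share fits gives B = 2.21. The first readings stand in a ratio of 1.65, but the west run has by then made more G than the east run, so its J stands lower, and I take first order in L. For the east run, with half the L, B doubles to 4.42; this loss ratio, J lost by its own route over J turned into G at the charge, is what I carry.

It gives a share of 38.2%, or 0.0956 M of G, while the east reading at 6.0 h is 0.1015 M. So the number falls 2.97 standard deviations of a single reading short, although the east readings are still rising there, from 0.0911 M at 3.8 h. B was read from the west run, which took more X than the east run, and the number holds X steady, so one number is not quite enough. If the charged G does nothing, the north run reaches 68.2% by the number and 70.6% by the east reading, and I commit to the middle, 69.4%.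

The forecast says 0.85 for the order and 67% for the north run, on a different ground from mine: “The catalyst seems to die with time”.

The flask gives an order of 1.1 and 69.0%.

    L + J + X → G + L (120.6 M⁻² h⁻¹)
    L + X ⇌ LX, settled at all times (1.390 M⁻¹)
    2 J → Xo (4.572 M⁻¹ h⁻¹)

The loss of J is what holds the north run down: the pairwise turning of J into Xo is the route that my loss ratio of 4.42 stands for. Take that step out, which puts the ratio at zero, and the north run at 6.0 h stands at 117% instead of 69.0%. With the charged G taken off, that run has made 86.8% of the J charged, against the 38.2% I reckoned from the ratio.

The data were generated by integration for substances that don't exist; noise was put on by code.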